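**Retrosynthetic overview**

- The target is reached from the all-cis 2-phenyl-1,3-dioxane carrying an (E)-hept-1-enyl group by alkene saturation, acetal hydrolysis, diacetylation and a final debenzylation of the phenol.
- Key disconnection: the C5–O bond and both acetal C–O bonds. The dioxane comes from (3R,5E)-1-aryldodec-5-ene-3,7-diol and benzaldehyde dimethyl acetal by rhenium(VII) 1,3-transposition of the C7 hydroxyl to C5 with benzylidene capture.
- The ene-diol comes from cross-metathesis (C5=C6) of the (R)-homoallylic alcohol with racemic oct-1-en-3-ol. That alcohol comes from (R)-epichlorohydrin by benzylic Grignard opening (C1–C2), epoxide re-closure and vinyl Grignard opening (C4–C5).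
- Feature used: the 1,3-syn pair of oxygen-bearing carbons C3 and C5 of the dodecane chain. The C5 oxygen is the allylic transposition partner of a C7 oxygen across C5=C6, and only an oxygen on C5 can close a six-membered 1,3-dioxane (O–C3–C4–C5–O plus the benzylidene carbon) with the C3 oxygen.
- Ring order: the arene is bought; the only ring made is this temporary 1,3-dioxane (step 6), opened again in step 8.

Key step: step 6

Remark: chain atoms are numbered as in the dodecane chain of the target (C1 carries the aryl group); racemic oct-1-en-3-ol is used on purpose, because the C7 configuration and the alkene geometry of the metathesis product are both erased by the equilibrating rhenium step.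

**Route**

Step 1
Reactants: 1 4-(benzyloxy)-3-methoxybenzyl alcohol
Product: 2 4-(benzyloxy)-3-methoxybenzyl chloride
Conditions: SOCl2 (1.2 equiv), CH2Cl2, 0 °C → rt; used crude
Reagents that add atoms: thionyl chloride, ClS(Cl)=O
Why: Chlorodehydroxylation of an electron-rich benzylic alcohol through its chlorosulfite (SNi/SN1-type substitution) is fast at 0 °C, and the aryl benzyl and methyl ethers are inert to the HCl formed.

Step 2
Reactants: 2 4-(benzyloxy)-3-methoxybenzyl chloride; 3 (R)-epichlorohydrin
Product: 5 (2R)-4-[4-(benzyloxy)-3-methoxyphenyl]-1-chlorobutan-2-ol, via benzylic Grignard reagent 4 (not isolated)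
Conditions: Mg turnings (3 equiv), THF, 0 °C, slow addition of 2; then CuI (10 mol%), 3, THF, −40 → 0 °C; aqueous work-up
Reagents that add atoms: none
Why: Magnesium insertion into the benzylic C–Cl bond gives Grignard reagent 4, which under copper(I) catalysis opens the oxirane of 3 at its unsubstituted carbon by SN2 attack (copper-catalysed Grignard epoxide opening) faster than it displaces chloride, so the carbinol carbon is not touched and is carried on as the R centre that becomes C3.

Step 3
Reactants: 5 (2R)-4-[4-(benzyloxy)-3-methoxyphenyl]-1-chlorobutan-2-ol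
Product: 6 (2R)-2-{2-[4-(benzyloxy)-3-methoxyphenyl]ethyl}oxirane
Conditions: NaOH (powdered, 2 equiv), Et2O, rt
Reagents that add atoms: none
Why: Intramolecular Williamson etherification (3-exo-tet closure of the chlorohydrin alkoxide) takes place at the achiral CH2Cl carbon, so the stereocentre keeps its configuration.

Step 4
Reactants: 6 (2R)-2-{2-[4-(benzyloxy)-3-methoxyphenyl]ethyl}oxirane; 7 vinylmagnesium bromide
Product: 8 (3R)-1-[4-(benzyloxy)-3-methoxyphenyl]hex-5-en-3-ol
Conditions: 7 (1.5 equiv), CuI (10 mol%), THF, −40 → −10 °C; aqueous work-up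
Reagents that add atoms: none
Why: Copper-catalysed SN2 opening of a monosubstituted epoxide by a vinyl Grignard reagent occurs at the terminal carbon, which forms the C4–C5 bond and leaves the C3 carbinol centre untouched.

Step 5
Reactants: 8 (3R)-1-[4-(benzyloxy)-3-methoxyphenyl]hex-5-en-3-ol; 9 oct-1-en-3-ol (racemic)
Product: 10 (3R,5E)-1-[4-(benzyloxy)-3-methoxyphenyl]dodec-5-ene-3,7-diol (mixture of C7 epimers)
Conditions: Grubbs II (5 mol%), 9 (3 equiv), CH2Cl2, 40 °C
Reagents that add atoms: none
Why: Ruthenium-catalysed olefin cross-metathesis of a fast-reacting homoallylic alkene with an excess of a slower secondary allylic alcohol favours the cross-product and its E isomer, free hydroxyl groups are tolerated, and neither the C7 configuration nor the E/Z ratio needs control because both are equilibrated in step 6.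

Step 6
Reactants: 10 (3R,5E)-1-[4-(benzyloxy)-3-methoxyphenyl]dodec-5-ene-3,7-diol (mixture of C7 epimers); 11 benzaldehyde dimethyl acetal
Product: 13 (2R,4R,6R)-4-{2-[4-(benzyloxy)-3-methoxyphenyl]ethyl}-6-[(1E)-hept-1-en-1-yl]-2-phenyl-1,3-dioxane (all-cis), via transposed 3,5-diol 12 (not isolated)
Conditions: Re2O7 (5 mol%), 11 (3 equiv), CH2Cl2, 0 °C → rt
Reagents that add atoms: none
Why: Rhenium(VII) oxide esterifies the allylic C7 hydroxyl, and the perrhenate rearranges suprafacially through a six-membered chair transition state with some allyl-cation character, so that the oxygen ends on C5 and the double bond moves to C6=C7 in an equilibrium that interconverts both C5 epimers and both alkene geometries; this is the known rhenium-catalysed 1,3-transposition of allylic alcohols run with in situ acetal capture of a 1,3-diol. The perrhenic acid present also exchanges the C3 hydroxyl into a mixed methyl benzylidene acetal, and its oxocarbenium ion is attacked by the C5 hydroxyl in a 6-endo-trig closure that forms the 1,3-dioxane, whereas the C7 hydroxyl would need an eight-membered ring. The new C5 stereocentre is set under thermodynamic control by the fixed (R)-C3 centre, because only the 3,5-syn diol gives a chair with the arylethyl and heptenyl groups both equatorial, while the anti acetal and the open diols stay in equilibrium through reversible acetalisation and transposition. The acetal carbon is set in the same way with phenyl equatorial, which makes the dioxane all-cis, and the E alkene is the favoured geometry of the equilibrating allyl system. The step needs C5-over-C7 regioselectivity and syn selectivity at C5, and both are secured by the non-allylic, configurationally stable C3 carbinol, which anchors the six-membered acetal sink so that the whole C7 epimer mixture and any Z-alkene converge on one product.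

Step 7
Reactants: 13 (2R,4R,6R)-4-{2-[4-(benzyloxy)-3-methoxyphenyl]ethyl}-6-[(1E)-hept-1-en-1-yl]-2-phenyl-1,3-dioxane
Product: 14 (2S,4R,6S)-4-{2-[4-(benzyloxy)-3-methoxyphenyl]ethyl}-6-heptyl-2-phenyl-1,3-dioxane (all-cis; descriptors change by CIP priority only)
Conditions: TsNHNH2 (6 equiv), NaOAc (6 equiv), DME/H2O, reflux
Reagents that add atoms: none
Why: Diimide, formed by base-induced fragmentation of the sulfonyl hydrazide, transfers two hydrogen atoms to the C6=C7 bond in a concerted syn fashion (diimide reduction) without hydrogenolysis of the allylic acetal C–O bond or of the benzyl ether, and no stereocentre is involved.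

Step 8
Reactants: 14 (2S,4R,6S)-4-{2-[4-(benzyloxy)-3-methoxyphenyl]ethyl}-6-heptyl-2-phenyl-1,3-dioxane
Product: 15 (3R,5S)-1-[4-(benzyloxy)-3-methoxyphenyl]dodecane-3,5-diol
Conditions: AcOH/H2O (4:1), 50 °C
Reagents that add atoms: none
Why: Acid-catalysed acetal hydrolysis breaks only the bonds to the benzylidene carbon, so the C3–O and C5–O bonds keep their configuration, and the aryl benzyl ether is stable to aqueous acetic acid.

Step 9
Reactants: 15 (3R,5S)-1-[4-(benzyloxy)-3-methoxyphenyl]dodecane-3,5-diol
Product: 16 (3R,5S)-1-[4-(benzyloxy)-3-methoxyphenyl]dodecane-3,5-diyl diacetate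
Conditions: Ac2O (4 equiv), pyridine, DMAP (cat.), CH2Cl2, rt
Reagents that add atoms: acetic anhydride, CC(=O)OC(C)=O
Why: DMAP-catalysed O-acylation of both secondary hydroxyl groups proceeds with retention because no bond to C3 or C5 is broken.

Step 10
Reactants: 16 (3R,5S)-1-[4-(benzyloxy)-3-methoxyphenyl]dodecane-3,5-diyl diacetate
Product: 17 (3R,5S)-1-(4-hydroxy-3-methoxyphenyl)dodecane-3,5-diyl diacetate (target)
Conditions: H2 (1 atm), 10% Pd/C, EtOAc, rt
Reagents that add atoms: none
Why: Palladium-catalysed hydrogenolysis cleaves the benzylic C–O bond of the aryl benzyl ether and leaves the secondary acetates, the methyl ether and the arene untouched, which frees the phenol of the target.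

**Compound list**

1 | 4-(benzyloxy)-3-methoxybenzyl alcohol | COc1cc(CO)ccc1OCc1ccccc1 | starting material
2 | 4-(benzyloxy)-3-methoxybenzyl chloride | COc1cc(CCl)ccc1OCc1ccccc1 | intermediate
3 | (R)-epichlorohydrin | ClC[C@H]1CO1 | starting material
4 | [4-(benzyloxy)-3-methoxybenzyl]magnesium chloride | COc1cc(C[Mg]Cl)ccc1OCc1ccccc1 | intermediate
5 | (2R)-4-[4-(benzyloxy)-3-methoxyphenyl]-1-chlorobutan-2-ol | COc1cc(CC[C@@H](O)CCl)ccc1OCc1ccccc1 | intermediate
6 | (2R)-2-{2-[4-(benzyloxy)-3-methoxyphenyl]ethyl}oxirane | COc1cc(CC[C@@H]2CO2)ccc1OCc1ccccc1 | intermediate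
7 | vinylmagnesium bromide | C=C[Mg]Br | starting material
8 | (3R)-1-[4-(benzyloxy)-3-methoxyphenyl]hex-5-en-3-ol | COc1cc(CC[C@@H](O)CC=C)ccc1OCc1ccccc1 | intermediate
9 | oct-1-en-3-ol (racemic) | CCCCCC(O)C=C | starting material
10 | (3R,5E)-1-[4-(benzyloxy)-3-methoxyphenyl]dodec-5-ene-3,7-diol (C7 epimers) | COc1cc(CC[C@@H](O)C/C=C/C(O)CCCCC)ccc1OCc1ccccc1 | intermediate
11 | benzaldehyde dimethyl acetal | COC(OC)c1ccccc1 | starting material
12 | (3R,6E)-1-[4-(benzyloxy)-3-methoxyphenyl]dodec-6-ene-3,5-diol (C5 epimers in equilibrium) | COc1cc(CC[C@@H](O)CC(O)/C=C/CCCCC)ccc1OCc1ccccc1 | intermediate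
13 | (2R,4R,6R)-4-{2-[4-(benzyloxy)-3-methoxyphenyl]ethyl}-6-[(1E)-hept-1-en-1-yl]-2-phenyl-1,3-dioxane (all-cis) | COc1cc(CC[C@@H]2C[C@H](/C=C/CCCCC)O[C@H](c3ccccc3)O2)ccc1OCc1ccccc1 | intermediate
14 | (2S,4R,6S)-4-{2-[4-(benzyloxy)-3-methoxyphenyl]ethyl}-6-heptyl-2-phenyl-1,3-dioxane (all-cis) | COc1cc(CC[C@@H]2C[C@H](CCCCCCC)O[C@H](c3ccccc3)O2)ccc1OCc1ccccc1 | intermediate
15 | (3R,5S)-1-[4-(benzyloxy)-3-methoxyphenyl]dodecane-3,5-diol | COc1cc(CC[C@@H](O)C[C@@H](O)CCCCCCC)ccc1OCc1ccccc1 | intermediate
16 | (3R,5S)-1-[4-(benzyloxy)-3-methoxyphenyl]dodecane-3,5-diyl diacetate | COc1cc(CC[C@@H](OC(C)=O)C[C@@H](OC(C)=O)CCCCCCC)ccc1OCc1ccccc1 | intermediate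
17 | (3R,5S)-1-(4-hydroxy-3-methoxyphenyl)dodecane-3,5-diyl diacetate | CCCCCCC[C@@H](C[C@@H](CCc1ccc(O)c(OC)c1)OC(C)=O)OC(C)=O | target

**Step count and risks**

Total step count: 10. Longest linear sequence: 10 steps (1 → 17).

Steps most likely to fail:

1. Step 6. The allylic perrhenate may ionise to a free allyl cation that is trapped by the C3 hydroxyl (cyclodehydration to a dihydropyran), attacked by the electron-rich arene or lost by elimination. Equilibration may also stay incomplete, leaving the anti acetal. Fallback: the C5 centre would be set by substrate-controlled reduction instead of thermodynamic acetalisation. Setting out from epoxide 6, the lithium anion of 2-heptyl-1,3-dithiane F1 (made from octanal and propane-1,3-dithiol with BF3·OEt2; n-BuLi, THF, −30 °C) would open the epoxide at its terminal carbon to give (2R)-4-[4-(benzyloxy)-3-methoxyphenyl]-1-(2-heptyl-1,3-dithian-2-yl)butan-2-ol F2. Dithiane hydrolysis (MeI, CaCO3, MeCN/H2O, 40 °C) would give (3R)-1-[4-(benzyloxy)-3-methoxyphenyl]-3-hydroxydodecan-5-one F3. Narasaka–Prasad reduction (Et2BOMe, NaBH4, THF/MeOH, −78 °C), with external hydride delivery to the six-membered boron chelate, should then give the 3,5-syn diol, which is compound 15; the route is rejoined there at step 9.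

2. Step 2. Wurtz-type homocoupling during magnesium insertion into the electron-rich benzylic chloride may consume the halide, and competing direct displacement of chloride in epichlorohydrin would erode the enantiomeric purity. Fallback: the benzylic carbon is used as the electrophile instead. Setting out from chloride 2, coupling with allylmagnesium bromide (THF, 0 °C) would give 1-(benzyloxy)-4-(but-3-en-1-yl)-2-methoxybenzene F4, and epoxidation (mCPBA, NaHCO3, CH2Cl2, 0 °C) would give racemic 2-{2-[4-(benzyloxy)-3-methoxyphenyl]ethyl}oxirane F5. Jacobsen hydrolytic kinetic resolution ((salen)Co(III)OAc, 0.55 equiv H2O; the catalyst enantiomer that hydrolyses the (S)-epoxide, expected to be the (R,R) complex) would leave the (R)-epoxide, which is compound 6, while the (S)-enantiomer is removed as its diol; the route is rejoined at step 4.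

3. Step 5. Self-metathesis of either alkene and ruthenium hydride-induced isomerisation of the allylic alcohol to a ketone may limit conversion to the cross-product. Fallback: the C5–C7 unit is built by acetylide chemistry. Setting out from epoxide 6, opening with lithium acetylide–ethylenediamine complex (DMSO, rt) would give (3R)-1-[4-(benzyloxy)-3-methoxyphenyl]hex-5-yn-3-ol F6. Its dianion (n-BuLi, 2.2 equiv, THF, −78 °C) would add to hexanal to give (3R)-1-[4-(benzyloxy)-3-methoxyphenyl]dodec-5-yne-3,7-diol F7 as a C7 epimer mixture. Trans-hydroalumination of the propargylic alcohol with Red-Al (THF, 0 °C → rt) should give the (E)-ene-diol, which is compound 10; the route is rejoined at step 6.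

**Further compounds**

F1 | step 6 | 2-heptyl-1,3-dithiane | CCCCCCCC1SCCCS1
F2 | step 6 | (2R)-4-[4-(benzyloxy)-3-methoxyphenyl]-1-(2-heptyl-1,3-dithian-2-yl)butan-2-ol | COc1cc(CC[C@@H](O)CC2(CCCCCCC)SCCCS2)ccc1OCc1ccccc1
F3 | step 6 | (3R)-1-[4-(benzyloxy)-3-methoxyphenyl]-3-hydroxydodecan-5-one | COc1cc(CC[C@@H](O)CC(=O)CCCCCCC)ccc1OCc1ccccc1
F4 | step 2 | 1-(benzyloxy)-4-(but-3-en-1-yl)-2-methoxybenzene | COc1cc(CCC=C)ccc1OCc1ccccc1
F5 | step 2 | racemic 2-{2-[4-(benzyloxy)-3-methoxyphenyl]ethyl}oxirane | COc1cc(CCC2CO2)ccc1OCc1ccccc1
F6 | step 5 | (3R)-1-[4-(benzyloxy)-3-methoxyphenyl]hex-5-yn-3-ol | COc1cc(CC[C@@H](O)CC#C)ccc1OCc1ccccc1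
F7 | step 5 | (3R)-1-[4-(benzyloxy)-3-methoxyphenyl]dodec-5-yne-3,7-diol (C7 epimers) | COc1cc(CC[C@@H](O)CC#CC(O)CCCCC)ccc1OCc1ccccc1
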